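All runs stem from a simulated flask for an exercise; noise was put on by code.

The nucleophile is what I would watch in a repeat of beta and theta.

common to all: electrophile 0.40 M

| flask | nucleophile | remark | time |
|---|---|---|---|
| Wednesday's | 1.2 equiv | run made earlier |  |
| Saturday's | 2.5 equiv | run made earlier |  |
| beta | 1.00 equiv |  | 3.0 min |
| theta | 2.00 equiv |  | 3.0 min |

| run | time / min | electrophile / % | product / % |
|---|---|---|---|
| Wednesday's | 0.417 | 95.6 | 4.5 |
| Wednesday's | 0.833 | 91.5 | 9.1 |
| Wednesday's | 1.33 | 86.8 | 13.5 |
| Wednesday's | 1.50 | 86.0 | 14.6 |
| Wednesday's | 2.00 | 81.9 | 18.0 |
| Wednesday's | 2.50 | 78.5 | 21.0 |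
| Wednesday's | 3.00 | 75.9 | 24.4 |
| Saturday's | 0.167 | 96.0 | 4.5 |
| Saturday's | 0.500 | 88.7 | 10.8 |
| Saturday's | 0.833 | 82.0 | 17.4 |
| Saturday's | 1.33 | 74.0 | 25.9 |
| Saturday's | 2.00 | 65.6 | 34.2 |
| Saturday's | 2.50 | 59.8 | 39.8 |
| Saturday's | 3.00 | 55.0 | 44.5 |

(each reading ± 0.3 percentage points)

- a reading or a percentage of product counts all its forms, free or not

- part of the electrophile that has reacted at the end, beta
- part of the electrophile that has reacted at the end, theta
- what raising the equivalents of nucleophile from its lowest to its highest value here does to the part of the electrophile that has reacted (changes below 5 percentage points count as none) (no change / it falls / it rises)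

I reckon in fractions of the charge, and with rates. The constant of a plain one-for-one rate law, as I read it, sags along both earlier runs, so I try a rule of my own: each electrophile reacted costs two nucleophile, one joining it and one lost to something unseen. The rate is then a start rate times two slowing factors, the fraction of electrophile left and the fraction of nucleophile left. Wednesday's last product reading gives 0.101 /min for the pace, the fraction of electrophile reacting per minute per equivalent of nucleophile at the charge. Saturday's gives 0.0992 /min, close to it, and these are separate runs.

Beta starts at 0.101 /min. Unslowed, that makes 30.3% in 3.0 min. With the slowing I get 20.7% for beta. By then the electrophile factor in beta is 79.3% and the nucleophile factor 58.6%, so by this reckoning beta ends near half its start rate. At two per electrophile, the nucleophile of beta is the limiting reagent. Theta starts twice as fast, and I get 37.7%, a rise of 17 percentage points.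

The forecast says 20.4%, 37.5% and it rises. It keeps the plain law and reads the sag as “mild inhibition or slowing, possibly product binding”. My figures stand slightly higher.

The flask gives 20.6% for beta, 37.5% for theta, and it rises, by 17 points.

    electrophile + nucleophile → acid set free + product (k = 0.250 /M/min)
    nucleophile + acid set free ⇌ protonated nucleophile, settled at all times (K = 2400 /M)
    crystals ⇌ product, rate k3*(cs3 - [product]) while solid is left; crystals form when [product] > cs3 (solubility = 0.0660 M, k = 2.10 /min)

At the end of beta, protonated nucleophile stands at 0.0822 M against 1.45 × 10⁻⁴ M of acid set free, and 59% of the nucleophile is free. The pace and these shares left then put beta's rate at the end at 0.0472 /min of the electrophile charged.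

For a neighbour of beta with 0.250 equiv of nucleophile, the pace gives 5.55%. The flask gives 5.52%, with 56% of its nucleophile free.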